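## Structural features

The target 23 is a cis-fused bicyclo[4.4.0]decane of the eremophilane type. The numbering used throughout is ring A = C1–C2–C3–C4–C5–C10 (saturated) and ring B = C5–C6–C7–C8–C9–C10, a cyclohexenone with the ketone at C8 and the double bond C6=C7. Ring A carries four contiguous stereocentres: C3 (S, angelate), C4 (R, methyl C15), the quaternary C5 (R, methyl C14) and C10 (R, H). The C3 oxygen, both methyl groups and H10 all lie on one face. A fifth stereocentre, C11 (R, methyl C13, methyl ester C12), sits on the C7 side chain and cannot be relayed from the ring. The fragile groups are the angelate (Z to E isomerisation whenever the acid is activated as an acyl donor), C11–H (alpha to the ester and allylic to C6=C7, so open to epimerisation and double-bond migration under base) and the enone. The real difficulty is the C4–C5–C10 triad around the quaternary carbon, which has to be built while C11 stays secure. The key step exploits two relationships. First, the C8 ketone and C6 are 1,5-related through C9, C10 and C5, so ring B is the aldol condensation product of a C6 aldehyde and a C8 ketone, and that 1,5-dicarbonyl is what a cyclobutane C5–C6–C9–C10 releases on retro-aldol cleavage of C6–C9. Second, the C3 oxygen is three bonds from C5 (O–C3–C4–C5), so it can be the enol-ether oxygen on C6 and deliver C6=C9 to a ring A alkene C5=C10 through a five-membered ring. The price is that this tether puts O3 trans to the C5 methyl, whereas 23 has them cis, so C3 must be inverted; the inversion is merged with the esterification.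

## Logic of the disconnections

23 to 21 + 22. The C3–O bond is cut on the alkyl side, so that the carboxylate of 22 displaces an activated O3 with inversion. The reason is that the tether of the key step needs O3 on the face opposite to the one it occupies in 23. The gain is that the angelate arrives last and 22 is never turned into an acyl donor. The demand is an SN2 displacement at a hindered secondary carbinol under neutral conditions, without elimination and without touching C11.

21 to 17 (through 20, 19 and 18). The C6=C7 bond is cut (aldol condensation), and in the retrosynthetic sense C6–C9 and C6–O3 are re-formed. This turns ring B into a donor–acceptor cyclobutane and turns the 3-hydroxyl into the ether oxygen of an oxolane; 21 and 17 are isomers. The demand is that acid alone opens C6–C9 selectively, that enolisation towards C7 leads on (closure from C9 would only rebuild the four-membered ring), and that O3 is released from C6.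

17 to 16. The bonds C5–C6 and C9–C10 are cut (key step). This removes two rings, the quaternary C5 and C10 in one operation and leaves a flat enol ether with only the C3/C4 pair on the ring and C11 on the chain. The demand is a productive excited state from an acyclic chromophore, straight regiochemistry, and delivery to the face of C5=C10 defined by O3.

16 to 10 + 15. The O3–C6 bond is cut (oxa-Michael addition of 10 to the ynone 15). The route becomes convergent and the two stereochemical domains (ring, C11) are made independently. The demand is addition of a hindered secondary alcohol under conditions that are not basic enough to disturb C11 or the 1,4-dicarbonyl unit.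

10 to 9 to 8, then back to 1 + 2. The C5=C10 bond is cut (ring-closing metathesis of 8, silyl ether removed at 9). The isopropenyl group of 8 comes from the methyl ketone 7 (C5=CH2 bond), and 7 from the amides 6 and 5 (C5–C14 bond). The C3–C4 bond of 4 is cut as a syn-aldol of 1 (through 3) with 2. A syn-aldol is chosen because a syn C3/C4 pair in the open chain becomes the trans pair in the ring. The demand is that C4, which is alpha to a carbonyl from 4 to 7, is not epimerised.

15 to 14 to 13 to 12 to 11. The C8–C9 bond is cut (acetylide acylation of 14). The acid 13 is unmasked from the mixed diester 12, which is made from the half-ester 11. The two carboxyls are thus told apart by protecting groups and not by a regioselective reaction, and C11 comes from the chiral pool. The demand is that the acetylide attacks only the amide of 14.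

## Other disconnections considered

Alternative 1: The cut is C1–C10. In the forward sense the primary iodide A1, a 4-methyl-4-alkylcyclohexa-2,5-dienone whose side chain already holds C4 and the silylated C3 oxygen, would be reduced to a C1 radical (silane hydrogen donor, azo initiator). The radical adds 6-exo to C10 of one enone arm and leaves the other arm as the C6=C7–C8 enone of A2.
- In its favour: ring A, C10 and the quaternary C5 are fixed in one step of a well-precedented type, the ring fusion is necessarily cis, and C3 already has the configuration of the target. On precedent and on the absence of a C3 inversion this alternative is better than the chosen plan.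
- Against it here: A2 is bare at C7, so the propanoate chain and C11 must be attached later at the alpha-carbon of an enone, where nothing nearby controls C11. The choice between the two diastereotopic enone arms rests on stereocentres in a freely rotating chain. A1 itself, a quaternary carbon next to a stereocentre, is laborious to make.
- Comparison: structurally both plans build the C4–C5–C10 triad by intramolecular delivery from a C3/C4 pair, and there they are equal. Mechanistically the radical closure is the safer step. In step economy the chosen plan should be shorter, because C7, C11 and C12 arrive with the chain and ring B needs no later C–C bond.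

Alternative 2: The cut is C6–C7 (and transiently C12–O). SmI2 would reduce the C6 aldehyde of A3 to a ketyl that adds to C7 of the E-enoate. The C6 alkoxide then lactonises onto C12 to give the trans-fused lactone A4, with C8 masked as a dithiane. Unmasking C8 and beta-elimination of the lactone carboxylate would later restore C6=C7 and free C12 for methylation.
- In its favour: ketyl–alkene cyclisations of this kind are established chemistry, so the key step is better precedented than step 13. C11 is set within a rigid lactone, and C3 has the target configuration.
- Against it here: the hard part of the molecule, the C4–C5–C10 triad with an aldehyde on the quaternary carbon, must already be present in A3 and is not addressed by the key step. Two of the three stereocentres it creates (C6, C7) are erased again. The dithiane costs steps, and the base-induced unzipping endangers C11.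
- Comparison: the chosen plan forms C5, C10 and both ring B bonds in its key step and takes C11 from the chiral pool; Alternative 2 forms one ring bond and C11. It is the equal of the chosen plan on C11 control and better on precedent, but weaker on what the key step achieves and on step count.

Alternative 3: The cuts are C3–C4 and C5–C10 (ring A by [4+2]). The dienophile A6, (E)-2-methylbut-2-enal, and the methylsuccinate-derived diene A5 would combine under a triflimide-activated B-(2-methylphenyl)diphenylprolinol oxazaborolidine to give the cyclohexene carbaldehyde A7.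
- In its favour: it is catalytic and convergent, sets C4, C5 and C10 in one bimolecular step, and the E geometry of A6 translates directly into the cis methyl groups. On stereochemical economy, on precedent and on needing no auxiliary it is better than the chosen plan.
- Against it here: C3 is a bare CH2 in A7. Oxygen would have to be introduced late by allylic oxidation next to C1=C2, where C3 competes with the tertiary allylic C10 and the new stereocentre is set without a strong bias. C1=C2 would then have to be saturated in the presence of the enone. A6 is a beta-substituted, alpha-branched and therefore sluggish dienophile, A5 is an unactivated 1-alkyl diene, and the endo/exo ratio decides C10.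
- Comparison: both plans converge on a C6 aldehyde/C8 ketone aldol for ring B, so they are equal there. The chosen plan has O3 from the first step and pays with one inversion; Alternative 3 has no inversion but pays with a late, less controllable oxidation. Overall length should be similar.

Key step: step 13

Remarks on the chemistry:
- Atom numbers C1–C15 are those defined under Structural features.
- 11 is assumed to be a catalogue compound; it is the standard product of auxiliary-controlled alkylation with tert-butyl bromoacetate.
- The configurations of 16 and 17 were rechecked against 23 and need no correction. C3 is (R) in 16, 17 and 21 and (S) in 23, as the tether requires; C4, C5, C10 and C11 keep one spatial arrangement from their creation to 23.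
- The design of 16 is refined in two points. The C6=C9 geometry is left as formed (E) and needs no control, because both isomers lead to the same biradical and C9 later becomes CH2. The two carboxyls of the side chain are differentiated by a tert-butyl/methyl pair, not by a regioselective reaction.

## Route

Step 1
Reactants: 1 (S)-4-benzyl-3-propanoyl-1,3-oxazolidin-2-one; 2 pent-4-enal
Product: 4 (S)-4-benzyl-3-[(2S,3R)-3-hydroxy-2-methylhept-6-enoyl]-1,3-oxazolidin-2-one, via Z-boron enolate 3 (not isolated)
Conditions: Bu2BOTf, iPr2NEt, CH2Cl2, 0 °C; 2, −78 → 0 °C; then pH 7 buffer, MeOH, 30% H2O2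
Reagents that add atoms: none
Why: Evans syn-aldol reaction; the Z-boron enolate 3 reacts through a chair Zimmerman–Traxler transition state on the face away from the benzyl group, which should set C4 (2S of the acyl chain) and C3 (3R) as the syn pair that becomes the trans C3/C4 pair of ring A.

Step 2
Reactants: 4 (S)-4-benzyl-3-[(2S,3R)-3-hydroxy-2-methylhept-6-enoyl]-1,3-oxazolidin-2-one
Product: 5 (2S,3R)-3-hydroxy-N-methoxy-N,2-dimethylhept-6-enamide
Conditions: MeNHOMe·HCl, AlMe3, CH2Cl2, −20 → 0 °C; aq. potassium sodium tartrate work-up
Reagents that add atoms: N,O-dimethylhydroxylamine hydrochloride, CNOC.Cl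
Why: Aluminium amide transamidation (Weinreb amide formation), assisted by the free beta-hydroxyl, should release the auxiliary under non-basic conditions that do not epimerise C4.

Step 3
Reactants: 5 (2S,3R)-3-hydroxy-N-methoxy-N,2-dimethylhept-6-enamide
Product: 6 (2S,3R)-3-{[tert-butyl(dimethyl)silyl]oxy}-N-methoxy-N,2-dimethylhept-6-enamide
Conditions: TBSOTf, 2,6-lutidine, CH2Cl2, 0 °C
Reagents that add atoms: tert-butyldimethylsilyl triflate, CC(C)(C)[Si](C)(C)OS(=O)(=O)C(F)(F)F
Why: Silyl ether formation blocks the C3 hydroxyl, so that the Grignard and ylide steps cannot trigger retro-aldol cleavage or beta-elimination.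

Step 4
Reactants: 6 (2S,3R)-3-{[tert-butyl(dimethyl)silyl]oxy}-N-methoxy-N,2-dimethylhept-6-enamide
Product: 7 (3S,4R)-4-{[tert-butyl(dimethyl)silyl]oxy}-3-methyloct-7-en-2-one
Conditions: MeMgBr, THF, 0 °C; aq. NH4Cl
Reagents that add atoms: methylmagnesium bromide, C[Mg]Br
Why: Grignard addition to a Weinreb amide stops at the chelated tetrahedral adduct, so the methyl ketone (new carbon C14) should form only on work-up and without over-addition.

Step 5
Reactants: 7 (3S,4R)-4-{[tert-butyl(dimethyl)silyl]oxy}-3-methyloct-7-en-2-one
Product: 8 tert-butyl{[(3R,4R)-2,3-dimethylocta-1,7-dien-4-yl]oxy}dimethylsilane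
Conditions: Ph3PCH3Br, KOtBu, THF, 0 °C → rt
Reagents that add atoms: methyltriphenylphosphonium bromide, C[P+](c1ccccc1)(c1ccccc1)c1ccccc1.[Br-]
Why: Wittig methylenation of the methyl ketone gives the isopropenyl group; with the unhindered ylide at 0 °C, olefination should be faster than enolisation towards C4, and the silyl ether prevents elimination.

Step 6
Reactants: 8 tert-butyl{[(3R,4R)-2,3-dimethylocta-1,7-dien-4-yl]oxy}dimethylsilane
Product: 9 tert-butyl{[(1R,2R)-2,3-dimethylcyclohex-3-en-1-yl]oxy}dimethylsilane
Conditions: second-generation Grubbs catalyst RuCl2(=CHPh)(H2IMes)(PCy3) (3 mol%), CH2Cl2, 40 °C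
Reagents that add atoms: none
Why: Ring-closing metathesis between the terminal vinyl group and the 1,1-disubstituted alkene closes the six-membered ring with the trisubstituted C5=C10 alkene; loss of ethene drives it and no stereocentre is touched.

Step 7
Reactants: 9 tert-butyl{[(1R,2R)-2,3-dimethylcyclohex-3-en-1-yl]oxy}dimethylsilane
Product: 10 (1R,2R)-2,3-dimethylcyclohex-3-en-1-ol
Conditions: Bu4NF, THF, rt
Reagents that add atoms: none
Why: Fluoride desilylation frees the C3 hydroxyl under conditions that leave the alkene and C4 untouched.

Step 8
Reactants: 11 (2R)-4-tert-butoxy-2-methyl-4-oxobutanoic acid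
Product: 12 4-tert-butyl 1-methyl (2R)-2-methylbutanedioate
Conditions: MeI, K2CO3, DMF, rt
Reagents that add atoms: iodomethane, CI
Why: O-Alkylation of the carboxylate (SN2 on iodomethane) installs the C12 methyl ester; carbonate does not deprotonate C11.

Step 9
Reactants: 12 4-tert-butyl 1-methyl (2R)-2-methylbutanedioate
Product: 13 (3R)-4-methoxy-3-methyl-4-oxobutanoic acid
Conditions: CF3CO2H, CH2Cl2, 0 °C → rt
Reagents that add atoms: none
Why: Acidolysis of the tert-butyl ester (loss of 2-methylpropene) leaves the methyl ester, so only the carboxyl destined to become C8 is freed.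

Step 10
Reactants: 13 (3R)-4-methoxy-3-methyl-4-oxobutanoic acid
Product: 14 methyl (2R)-4-[methoxy(methyl)amino]-2-methyl-4-oxobutanoate
Conditions: MeNHOMe·HCl, EDC·HCl, N-methylmorpholine, CH2Cl2, 0 °C → rt
Reagents that add atoms: N,O-dimethylhydroxylamine hydrochloride, CNOC.Cl
Why: Carbodiimide amide coupling; the activated carboxyl is beta to C11, so no racemisation pathway is open.

Step 11
Reactants: 14 methyl (2R)-4-[methoxy(methyl)amino]-2-methyl-4-oxobutanoate
Product: 15 methyl (2R)-2-methyl-4-oxohex-5-ynoate
Conditions: HC≡CMgBr, THF, 0 °C; inverse quench into cold aq. NaHSO4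
Reagents that add atoms: ethynylmagnesium bromide, C#C[Mg]Br
Why: Alkynyl Grignard acylation by a Weinreb amide; the chelated adduct prevents over-addition, the alpha-branched methyl ester is much less reactive towards an alkynyl Grignard at 0 °C, and the acidic quench protonates the released amine before it can add to the ynone.

Step 12
Reactants: 10 (1R,2R)-2,3-dimethylcyclohex-3-en-1-ol; 15 methyl (2R)-2-methyl-4-oxohex-5-ynoate
Product: 16 methyl (2R,5E)-6-{[(1R,2R)-2,3-dimethylcyclohex-3-en-1-yl]oxy}-2-methyl-4-oxohex-5-enoate
Conditions: PMe3 (0.2 equiv), CH2Cl2, 0 °C → rt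
Reagents that add atoms: none
Why: Phosphine-catalysed oxa-Michael addition of an alcohol to a terminal ynone; the phosphine–ynone zwitterion deprotonates the alcohol and the alkoxide adds at the terminal carbon, which should give the E-beta-alkoxy enone under essentially neutral conditions that spare C11.

Step 13
Reactants: 16 methyl (2R,5E)-6-{[(1R,2R)-2,3-dimethylcyclohex-3-en-1-yl]oxy}-2-methyl-4-oxohex-5-enoate
Product: 17 oxa-bridged cyclobutane photoadduct: methyl (2R)-2-methyl-4-oxobutanoate acylated at C8 onto C9 of a cyclobutane C5–C6–C9–C10 that is fused to ring A along C5–C10 and to an oxolane O–C3–C4–C5–C6 along C5–C6; configuration (3R,4R,5S,6S,9R,10R,11R) in the skeleton numbering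
Conditions: hν (300 nm, Pyrex), degassed acetone, 5 mM, Ar, 10 °C
Reagents that add atoms: none
Why: Proposed new method: excitation (direct or by triplet transfer from acetone) should give the enone triplet, whose beta-carbon C6 bonds to C5 of the ring alkene, and the 1,4-biradical (C9 alpha-keto radical, C10 secondary radical) should close by C9–C10 bonding after intersystem crossing; the closest known reaction types are the intramolecular [2+2] photocycloaddition of cyclic 3-alkenyloxy enones and the de Mayo photocycloaddition–retro-aldol sequence, the untested element being an acyclic O-tethered beta-alkoxy enone. The oxolane (O, C3, C4, C5, C6) closes in the 1,5-mode (5-exo attack of C6 on C5), and the cyclobutane (C5, C6, C9, C10) closes by recombination of the 1,4-biradical. C5 is controlled by the tether: only an axial O3 can reach C5, so C6 arrives on the face of O3, which is opposite to the C4 methyl, and the C5 methyl ends cis to the C4 methyl. C10 is controlled by the cis fusion that a four-membered ring enforces, so H10 ends cis to the C5 methyl. C6 is fixed by the cis-fused oxolane, and C9 (acyl trans to O) is free but irrelevant because it becomes CH2 in step 14. The step needs straight over crossed regiochemistry, which the three-atom tether secures because bridging C3 to C10 would force ring A into a boat, and it needs cycloaddition to outrun E/Z isomerisation, which wastes photons but not material since both isomers feed the same biradical. The reactive conformer (O3 axial, C4 methyl pseudoaxial) is favoured by relief of allylic 1,2-strain between the two methyl groups, and dilution, degassing and the Pyrex cut-off should suppress dimerisation and secondary cleavage of 17.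

Step 14
Reactants: 17 oxa-bridged cyclobutane photoadduct
Product: 21 methyl (2R)-2-[(4aR,7R,8R,8aR)-7-hydroxy-8,8a-dimethyl-3-oxo-3,4,4a,5,6,7,8,8a-octahydronaphthalen-2-yl]propanoate (3-epi-hydroxy enone; 3R,4R,5R,10R,11R), via lactol 18 (not isolated), via keto aldehyde 19 (not isolated), via ketol 20 (not isolated)
Conditions: TsOH·H2O (0.2 equiv), PhMe, 23 → 70 °C
Reagents that add atoms: none
Why: Acid-promoted retro-aldol opening of a donor–acceptor cyclobutane (de Mayo-type fragmentation): the protonated C8 carbonyl pulls and O3 pushes so that C6–C9 breaks, and water traps the oxocarbenium ion as lactol 18 in equilibrium with keto aldehyde 19. Acid-catalysed intramolecular aldol condensation can only lead on from C7 (attack from C9 would rebuild the four-membered ring), and dehydration of ketol 20 gives the enone. C5 and C10 are untouched, C6 and C9 lose their stereochemistry, and the absence of base protects C11.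

Step 15
Reactants: 21 3-epi-hydroxy enone; 22 angelic acid, (2Z)-2-methylbut-2-enoic acid
Product: 23 methyl (2R)-2-[(4aR,7S,8R,8aR)-8,8a-dimethyl-7-{[(2Z)-2-methylbut-2-enoyl]oxy}-3-oxo-3,4,4a,5,6,7,8,8a-octahydronaphthalen-2-yl]propanoate (CNP0323033.1; 3S,4R,5R,10R,11R)
Conditions: PPh3, DIAD, PhMe, 0 °C → rt
Reagents that add atoms: none
Why: Mitsunobu esterification; the alcohol is activated as an alkoxyphosphonium ion and the angelate anion displaces it by SN2 with inversion, which should set C3 (S), and because the acid acts only as a nucleophile and is never an activated acyl donor the Z double bond should survive.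

## Compound list

1 | (S)-4-benzyl-3-propanoyl-1,3-oxazolidin-2-one | CCC(=O)N1[C@@H](Cc2ccccc2)COC1=O | starting material
2 | pent-4-enal | C=CCCC=O | starting material
3 | dibutylboron Z-enolate of 1, (4S)-4-benzyl-3-[(1Z)-1-[(dibutylboranyl)oxy]prop-1-en-1-yl]-1,3-oxazolidin-2-one | CCCCB(CCCC)O/C(=C\C)N1[C@@H](Cc2ccccc2)COC1=O | intermediate (not isolated)
4 | (S)-4-benzyl-3-[(2S,3R)-3-hydroxy-2-methylhept-6-enoyl]-1,3-oxazolidin-2-one | C=CCC[C@@H](O)[C@H](C)C(=O)N1[C@@H](Cc2ccccc2)COC1=O | intermediate
5 | (2S,3R)-3-hydroxy-N-methoxy-N,2-dimethylhept-6-enamide | C=CCC[C@@H](O)[C@H](C)C(=O)N(C)OC | intermediate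
6 | (2S,3R)-3-{[tert-butyl(dimethyl)silyl]oxy}-N-methoxy-N,2-dimethylhept-6-enamide | C=CCC[C@@H](O[Si](C)(C)C(C)(C)C)[C@H](C)C(=O)N(C)OC | intermediate
7 | (3S,4R)-4-{[tert-butyl(dimethyl)silyl]oxy}-3-methyloct-7-en-2-one | C=CCC[C@@H](O[Si](C)(C)C(C)(C)C)[C@H](C)C(C)=O | intermediate
8 | tert-butyl{[(3R,4R)-2,3-dimethylocta-1,7-dien-4-yl]oxy}dimethylsilane | C=CCC[C@@H](O[Si](C)(C)C(C)(C)C)[C@H](C)C(C)=C | intermediate
9 | tert-butyl{[(1R,2R)-2,3-dimethylcyclohex-3-en-1-yl]oxy}dimethylsilane | CC(C)(C)[Si](C)(C)O[C@@H]1CCC=C(C)[C@H]1C | intermediate
10 | (1R,2R)-2,3-dimethylcyclohex-3-en-1-ol | O[C@@H]1CCC=C(C)[C@H]1C | intermediate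
11 | (2R)-4-tert-butoxy-2-methyl-4-oxobutanoic acid | C[C@H](CC(=O)OC(C)(C)C)C(=O)O | starting material
12 | 4-tert-butyl 1-methyl (2R)-2-methylbutanedioate | COC(=O)[C@H](C)CC(=O)OC(C)(C)C | intermediate
13 | (3R)-4-methoxy-3-methyl-4-oxobutanoic acid | COC(=O)[C@H](C)CC(=O)O | intermediate
14 | methyl (2R)-4-[methoxy(methyl)amino]-2-methyl-4-oxobutanoate | COC(=O)[C@H](C)CC(=O)N(C)OC | intermediate
15 | methyl (2R)-2-methyl-4-oxohex-5-ynoate | COC(=O)[C@H](C)CC(=O)C#C | intermediate
16 | methyl (2R,5E)-6-{[(1R,2R)-2,3-dimethylcyclohex-3-en-1-yl]oxy}-2-methyl-4-oxohex-5-enoate | COC(=O)[C@H](C)CC(=O)/C=C/O[C@@H]1CCC=C(C)[C@H]1C | intermediate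
17 | oxa-bridged cyclobutane photoadduct (cyclobutane C5–C6–C9–C10, oxolane O–C3–C4–C5–C6, acyl on C9; 3R,4R,5S,6S,9R,10R,11R) | COC(=O)[C@H](C)CC(=O)[C@H]1[C@@H]2O[C@@H]3CC[C@H]1[C@@]2(C)[C@H]3C | intermediate
18 | lactol: ring A with the oxolane O–C3–C4–C5–C6 carrying OH on C6 (both C6 epimers) and the chain CH2C(=O)CH2CH(CH3)CO2CH3 on C10; 3R,4R,5S,10R,11R | COC(=O)[C@H](C)CC(=O)C[C@H]1CC[C@H]2OC(O)[C@]1(C)[C@H]2C | intermediate (not isolated)
19 | methyl (2R)-5-[(1R,2S,3R,4R)-2-formyl-4-hydroxy-2,3-dimethylcyclohexyl]-2-methyl-4-oxopentanoate | COC(=O)[C@H](C)CC(=O)C[C@H]1CC[C@@H](O)[C@H](C)[C@@]1(C)C=O | intermediate (not isolated)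
20 | ketol: 6-hydroxy-6,7-dihydro form of 21 (mixture at C6 and C7) | O[C@@H]1CC[C@@H]2CC(=O)C([C@@H](C)C(=O)OC)C(O)[C@]2(C)[C@H]1C | intermediate (not isolated)
21 | methyl (2R)-2-[(4aR,7R,8R,8aR)-7-hydroxy-8,8a-dimethyl-3-oxo-3,4,4a,5,6,7,8,8a-octahydronaphthalen-2-yl]propanoate | O[C@@H]1CC[C@@H]2CC(=O)C([C@@H](C)C(=O)OC)=C[C@]2(C)[C@H]1C | intermediate
22 | angelic acid, (2Z)-2-methylbut-2-enoic acid | C/C=C(/C)C(=O)O | starting material
23 | methyl (2R)-2-[(4aR,7S,8R,8aR)-8,8a-dimethyl-7-{[(2Z)-2-methylbut-2-enoyl]oxy}-3-oxo-3,4,4a,5,6,7,8,8a-octahydronaphthalen-2-yl]propanoate | C/C=C(/C)C(=O)O[C@H]1CC[C@@H]2CC(=O)C([C@@H](C)C(=O)OC)=C[C@]2(C)[C@H]1C | target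

## Step count and least certain steps

Total step count: 15. Longest linear sequence: 11 steps (1–7, then 12–15). The side-chain branch has 4 steps (8–11) before the union in step 12.

**Step 13 (key step, proposed new method).** The most likely failure is that the acyclic enone triplet relaxes by twisting about C6=C9 faster than C6 bonds to C5, so that light is spent on E/Z cycling. From the Z isomer, hydrogen transfer from C3–H to the carbonyl oxygen could then divert material, and prolonged irradiation could cleave the product ketone.

The fallback uses known chemistry, sets out from 10 and returns at 17: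
- 10 is added to but-3-yn-2-one (PMe3 cat., CH2Cl2) to give (3E)-4-{[(1R,2R)-2,3-dimethylcyclohex-3-en-1-yl]oxy}but-3-en-2-one F1.
- 1,2-Reduction (NaBH4, CeCl3, MeOH, −78 °C, NaHCO3 work-up) gives the allylic alcohol (3E)-4-{[(1R,2R)-2,3-dimethylcyclohex-3-en-1-yl]oxy}but-3-en-2-ol F2, a 1,6-diene without an enone chromophore.
- The CuOTf-catalysed intramolecular [2+2] photocycloaddition of 1,6-dienes (254 nm, Et2O) is a known reaction of homoallyl vinyl ethers that tolerates allylic hydroxyl groups. It proceeds through a ground-state complex of monovalent copper with both alkenes, so there is no free triplet to lose by isomerisation. It should give the cyclobutyl carbinol F3 with the same oxolane/cyclobutane framework; the configuration at C9 and at the carbinol is immaterial.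
- Dess–Martin periodinane oxidation gives the cyclobutyl methyl ketone F4.
- Kinetic deprotonation of the methyl group (LiN(iPr)2, THF, −78 °C) and SN2 alkylation with methyl (R)-2-{[(trifluoromethyl)sulfonyl]oxy}propanoate (inversion) installs C11, C12 and C13 and gives 17.

**Step 14.** The most likely failure is re-addition of the freed C3 hydroxyl to C6 (intramolecular oxa-Michael), or arrest of the cascade before the beta-elimination, because O3 and C6 remain 1,3-diaxially disposed on ring A. Material would then rest as the oxa-bridged beta-alkoxy ketone instead of 21. A lesser risk is slow condensation at the neopentyl C6.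

The fallback sets out from 17 and returns at 21:
- Acid treatment of 17 at room temperature is allowed to converge on the oxa-bridged keto ether F5 (O3 bonded to C6, ring B saturated).
- F5 is opened irreversibly by soft enolisation and silyl-triflate-assisted beta-elimination (Et3SiOTf, Et3N, CH2Cl2, −78 → 0 °C, mild aqueous work-up), a known way of opening beta-alkoxy ketones. It traps O3 as the silyl ether and gives the 3-O-triethylsilyl enone F6.
- Buffered HF·pyridine (THF, 0 °C) releases 21 immediately before step 15.

**Step 15.** The most likely failure is a slow SN2 displacement at a secondary carbinol flanked by the C4 methine and close to the quaternary C5, with a nucleophile that is only moderately acidic. This would favour elimination towards C2=C3 or acyl transfer with retention.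

The fallback sets out from 21 and returns at 23:
- Dess–Martin periodinane oxidation gives the 3,8-diketone F7.
- Chemoselective reduction of the saturated C3 ketone in the presence of the enone (NaBH4, MeOH/CH2Cl2, −78 °C) should deliver hydride from the face opposite to the two methyl groups and give the 3-epimeric, target-configured alcohol F8. The C4 centre, now alpha to a ketone, must not be exposed to base at the stage of F7.
- Acylation of F8 with the mixed anhydride of 22 and 2,4,6-trichlorobenzoyl chloride (Et3N, PhMe, 80 °C, no nucleophilic catalyst) gives 23. This is the known way to form angelates without Z/E isomerisation.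

**Step 12.** The most likely failure is that the hindered secondary alcohol adds too slowly, so that the phosphine-activated ynone oligomerises or a second alcohol adds to the product.

The fallback sets out from 15 (with 10) and returns at 16:
- Hydrochlorination of 15 (LiCl, AcOH, MeCN) gives the beta-chlorovinyl ketone methyl (2R,5Z)-6-chloro-2-methyl-4-oxohex-5-enoate F9.
- Addition–elimination with the sodium alkoxide of 10 (NaH, THF, −20 °C, alkoxide added to F9) gives 16.

## Further compounds

F1 | step 13 | (3E)-4-{[(1R,2R)-2,3-dimethylcyclohex-3-en-1-yl]oxy}but-3-en-2-one | CC(=O)/C=C/O[C@@H]1CCC=C(C)[C@H]1C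
F2 | step 13 | (3E)-4-{[(1R,2R)-2,3-dimethylcyclohex-3-en-1-yl]oxy}but-3-en-2-ol (carbinol epimers) | CC(O)/C=C/O[C@@H]1CCC=C(C)[C@H]1C
F3 | step 13 | cyclobutyl carbinol: framework of 17 with CH(OH)CH3 on C9 (carbinol epimers) | CC(O)[C@H]1[C@@H]2O[C@@H]3CC[C@H]1[C@@]2(C)[C@H]3C
F4 | step 13 | cyclobutyl methyl ketone: framework of 17 with an acetyl group on C9 | CC(=O)[C@H]1[C@@H]2O[C@@H]3CC[C@H]1[C@@]2(C)[C@H]3C
F5 | step 14 | oxa-bridged keto ether: cis-decalin-8-one with O linking C3 and C6 and the propanoate chain on C7 (C7 epimers) | COC(=O)[C@H](C)C1C(=O)C[C@H]2CC[C@H]3O[C@@H]1[C@]2(C)[C@H]3C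
F6 | step 14 | 3-O-triethylsilyl ether of 21 | CC[Si](CC)(CC)O[C@@H]1CC[C@@H]2CC(=O)C([C@@H](C)C(=O)OC)=C[C@]2(C)[C@H]1C
F7 | step 15 | 3,8-diketone: methyl (2R)-2-[(4aR,8R,8aR)-8,8a-dimethyl-3,7-dioxo-3,4,4a,5,6,7,8,8a-octahydronaphthalen-2-yl]propanoate | O=C1CC[C@@H]2CC(=O)C([C@@H](C)C(=O)OC)=C[C@]2(C)[C@H]1C
F8 | step 15 | target-configured alcohol: methyl (2R)-2-[(4aR,7S,8R,8aR)-7-hydroxy-8,8a-dimethyl-3-oxo-3,4,4a,5,6,7,8,8a-octahydronaphthalen-2-yl]propanoate | O[C@H]1CC[C@@H]2CC(=O)C([C@@H](C)C(=O)OC)=C[C@]2(C)[C@H]1C
F9 | step 12 | methyl (2R,5Z)-6-chloro-2-methyl-4-oxohex-5-enoate | COC(=O)[C@H](C)CC(=O)/C=C\Cl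
A1 | alternative 1 | 4-[(2R,3S)-3-{[tert-butyl(dimethyl)silyl]oxy}-5-iodopentan-2-yl]-4-methylcyclohexa-2,5-dien-1-one | CC(C)(C)[Si](C)(C)O[C@@H](CCI)[C@H](C)C1(C)C=CC(=O)C=C1
A2 | alternative 1 | (4aR,5R,6S,8aR)-6-{[tert-butyl(dimethyl)silyl]oxy}-4a,5-dimethyl-4a,5,6,7,8,8a-hexahydronaphthalen-2(1H)-one | CC(C)(C)[Si](C)(C)O[C@H]1CC[C@@H]2CC(=O)C=C[C@]2(C)[C@H]1C
A3 | alternative 2 | ring A aldehyde with the dithiane-masked E-enoate chain on C10: methyl (2E)-2-methyl-3-(2-{[2-formyl-4-silyloxy-2,3-dimethylcyclohexyl]methyl}-1,3-dithian-2-yl)prop-2-enoate | CC(C)(C)[Si](C)(C)O[C@H]1CC[C@H](CC2(SCCCS2)/C=C(\C)C(=O)OC)[C@](C)(C=O)[C@H]1C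
A4 | alternative 2 | trans-fused tricyclic gamma-lactone with C8 as 1,3-dithiane and C3 as silyl ether | CC(C)(C)[Si](C)(C)O[C@H]1CC[C@@H]2CC3(SCCCS3)[C@@H]4[C@@H](C)C(=O)O[C@H]4[C@]2(C)[C@H]1C
A5 | alternative 3 | methyl (2R)-2-methyl-3-{2-[(2E)-penta-2,4-dien-1-yl]-1,3-dioxolan-2-yl}propanoate | C=C/C=C/CC1(C[C@@H](C)C(=O)OC)OCCO1
A6 | alternative 3 | (2E)-2-methylbut-2-enal | C/C=C(\C)C=O
A7 | alternative 3 | ring A cyclohexene carbaldehyde (C5 formyl and methyl, C4 methyl, ketal-masked chain on C10, C1=C2 alkene) | C1C=C[C@H](CC2(C[C@@H](C)C(=O)OC)OCCO2)[C@](C)(C=O)[C@H]1C
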